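## Analysis of the target

Compound 13 (CNP0147493.0) has no fused or bridged rings: it is a bibenzyl whose rings A and B are joined by a CH2CH2 bridge and which carries three 4-hydroxybenzyl groups. The numbering used here is: ring A has OCH3 on C1, H on C2, OH on C3, 4-hydroxybenzyl groups on C4 and C6 and the bridge on C5; ring B has the bridge on C1, OH on C3 and the third 4-hydroxybenzyl group on C6. The molecule is achiral, with no stereocentre and no double-bond geometry, so any stereocentre made on the way has to be erased again. The sensitive groups are the five free phenols, which oxidise easily, and the three electron-rich diarylmethane links, which can ionise in strong acid; the single methyl ether must also stay distinct from the five hydroxyl groups, which calls for phenol protection that comes off without touching O–CH3. The difficulty is positional control and crowding: ring A is pentasubstituted with its bridge carbon C5 flanked by two benzyl groups, while C2 of ring A (between the two oxygens) and C2 and C4 of ring B must stay unsubstituted, a distinction that direct benzylation of the bibenzyl with a benzyl cation would not make. The strategy rests on one feature: each benzylic CH2 is bonded to a core carbon para to a ring oxygen (C4 and C6 of ring A, where it is also ortho to the second oxygen, and C6 of ring B), and these are the positions that electrophilic halogenation of the protected core picks out. Each CH2 can therefore be carried as a formyl group on the core, and the three identical outer rings can be brought in together by one aryl nucleophile used in threefold amount.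

## Retrosynthetic reasoning

**13 back to 12.** The three diarylmethane CH2 groups are taken back to secondary carbinols and the five phenols to benzyl ethers, giving the tris(diarylcarbinol) 12. No carbon–carbon bond is cut. The gain is that doubly benzylic C–OH bonds and O–CH2Ph bonds are broken by the same catalytic hydrogenolysis, while O–CH3 is not. The forward step has to cleave eight benzylic C–O bonds without reducing a ring, and it erases the three carbinol stereocentres.

**12 back to 9 and three molecules of 11.** The three bonds between the carbinol carbons and the outer 4-oxygenated phenyl rings are cut. Cutting on this side of the carbinol carbon, rather than between it and the core, leaves three identical formyl groups on the core (trialdehyde 9). All three outer rings then come from one nucleophile, the Grignard reagent 11; three molecules of it are needed per molecule of 9, and each is made from one molecule of bromide 10. Three skeletal bonds are formed in one operation, and ring B needs no separate diarylmethane synthesis. The forward reaction must reach complete threefold addition, including at the two formyl groups of ring A that have two ortho substituents.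

**9 back to 7 through 8.** The three formyl carbons are removed from C4 and C6 of ring A and C6 of ring B. This leads to the threefold aryllithium 8 and from there to tribromide 7. Electrophilic formylation could not place two formyl groups on ring A, because the first one deactivates the ring. Bromine can be placed three times, and each C–Br bond is then a latent C–CHO bond.

**7 back to 6.** The three C–Br bonds are cut, which leads to the protected bibenzyl 6. The forward reaction relies on the directing effects of the three ring oxygens. On ring A the positions para to one oxygen and ortho to the other (C4, C6) react, while C2 is shielded by two alkoxy groups. On ring B the position para to the benzyloxy group (C6) reacts.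

**6 back to 2 and 5.** The bond between C5 of ring A and the adjacent bridge carbon is cut. This gives aryl bromide 2 and the primary alkylborane 5, to be joined by an sp2–sp3 cross-coupling. Cutting the central CH2–CH2 bond would need an sp3–sp3 coupling. Going through a stilbene would need a hydrogenation that strips the benzyl ethers too early.

**5 back to 4, 4 back to 3, and 2 back to 1.** Borane 5 comes from anti-Markovnikov hydroboration of styrene 4. Styrene 4 comes from aldehyde 3 by one-carbon olefination. Bromide 2 comes from phenol 1 by O-benzylation. Compounds 1, 3 and 10 are catalogue compounds.

## Alternatives that were turned down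

**Alternative 1:** Ring A is built from acyclic pieces by cutting C4–C5 and C1–C2.
- Disconnection: keto ester A1 supplies C2, C3 and C4 with the C4 benzyl group. Allenoate A2 supplies C1, C6 and C5 with the C6 benzyl group, the bridge and the complete ring B.
- Forward key step: the dianion of A1 adds through its gamma carbon to the central allene carbon of A2. The remaining keto ester enolate carbon then closes onto the ester carbonyl of A2 with loss of the ester alkoxide, and tautomerisation gives the aromatic resorcylate A3.
- For it: every ring A substituent is fixed by connectivity and not by directing effects, and the fully substituted ring forms in one operation. On positional certainty at ring A it is stronger than the chosen route.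
- Against it:
  - A2 is a multistep target that already contains ring B with its diarylmethane, so that problem is only moved.
  - A2 has acidic benzylic and allenic protons facing a strongly basic dianion.
  - The bond-forming carbon of A1 is secondary and the acceptor carbon of A2 is fully substituted, so three contiguous substituted ring carbons are made under heavy steric load.
  - After ring formation the tert-butyl ester of A3 must be removed and the acid decarboxylated. One of two equivalent hydroxyl groups must then be methylated. Symmetry makes either one correct, but stopping at mono-methylation is statistical.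
- Comparison: the chosen route gets the same positions from well-understood directing effects on 6, uses three simple catalogue compounds and is clearly shorter.

**Alternative 2:** An aryne spanning C5–C6 of ring A is inserted into a keto ester.
- Disconnection: the C5–bridge bond and the C6–benzylic carbon bond are cut, leading to silyl triflate A4 and keto ester A5.
- Forward key step: fluoride converts A4 into the aryne. The enolate carbon of A5 adds to C5, the aryl anion at C6 attacks the ketone, and the four-membered alkoxide fragments to give A6, with CH2CO2CH3 on C5 and the aroyl group on C6.
- For it: two adjacent carbon–carbon bonds are made under mild, nearly neutral conditions with an unambiguous ortho relationship. The methoxy group next to C6 polarises the aryne so that the nucleophile goes to C5. On mildness it is stronger than the chosen route.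
- Against it:
  - Only two of the required bonds are formed.
  - The C4 benzyl group must already be in A4, a pentasubstituted ortho-silyl aryl triflate that needs a long preparation.
  - That benzyl group flanks C5 and sterically opposes the attack the methoxy group directs.
  - After A6, ring B with its own benzyl group still has to be attached at the ester carbon, and two carbonyl carbons must be deoxygenated.
- Comparison: the step count is the highest of the four. The chosen route forms all three diarylmethane carbons in one reaction from 9 and needs no late carbonyl manipulation beyond the final hydrogenolysis.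

**Alternative 3:** Both benzylic bonds of ring A and the C5–bridge bond are made in one palladium relay.
- Disconnection: iodoarene A7, two equivalents of benzyl chloride A8 and the ring B styrene A9.
- Forward key step: a palladium catalyst with a strained bicyclic olefin mediator and a carbonate base benzylates both ortho C–H positions of A7 with A8, then couples the ipso carbon with A9 in a Heck termination. This gives the (E)-stilbene A10. One hydrogenation of A10 would reduce the alkene and remove all five benzyl ethers to give 13.
- For it: this is the most convergent plan. Three bonds form in one operation, the positions are fixed by the iodine atom, and only two steps lead from the fragments to 13. It is stronger than the chosen route in bonds per step, and in step count probably equal or better.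
- Against it:
  - A9 already contains the ring B diarylmethane and needs its own synthesis.
  - A8 is an electron-rich benzylic chloride that ionises easily and adds oxidatively to zerovalent palladium. This opens direct benzylation of A9 and homocoupling in competition with the relay.
  - Each C–H bond to be palladated lies between the carbon–palladium carbon and an alkoxy-bearing carbon.
  - The Heck termination has to take place at an aryl palladium flanked by two benzyl groups, with an ortho-substituted styrene.
  - The correct order of four bond-forming events among three components has to be maintained.
- Comparison: the chosen route offers predictability instead. Every step is a two-component reaction of an elementary type, and the key step has conversion as its only variable.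

Key step: step 6

Remark on the chemistry: 12 is carried as the mixture of diastereomers that three independent additions produce. No control or separation is attempted, because step 7 converts all three carbinol carbons into CH2.

## Route

Step 1
Reactants: 1 3-bromo-5-methoxyphenol
Product: 2 1-(benzyloxy)-3-bromo-5-methoxybenzene
Conditions: BnBr, K2CO3, DMF, rt
Reagents that add atoms: benzyl bromide, BrCc1ccccc1
Why: Williamson ether synthesis; the phenoxide is the only nucleophile present and the aryl bromide and methyl ether are inert.

Step 2
Reactants: 3 3-(benzyloxy)benzaldehyde
Product: 4 1-(benzyloxy)-3-ethenylbenzene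
Conditions: Ph3PCH3Br, KOtBu, THF, 0 °C to rt
Reagents that add atoms: methyltriphenylphosphonium bromide, C[P+](c1ccccc1)(c1ccccc1)c1ccccc1.[Br-]
Why: Wittig methylenation of a non-enolisable aromatic aldehyde; no stereochemical issue arises for a terminal alkene.

Step 3
Reactants: 4 1-(benzyloxy)-3-ethenylbenzene; 2 1-(benzyloxy)-3-bromo-5-methoxybenzene
Product: 6 1-(benzyloxy)-3-{2-[3-(benzyloxy)phenyl]ethyl}-5-methoxybenzene, via 9-[2-(3-benzyloxyphenyl)ethyl]-9-borabicyclo[3.3.1]nonane 5 (not isolated)
Conditions: 9-BBN, THF, 0 °C to rt; then 2, PdCl2(dppf) (cat.), 3 M aq NaOH, THF, 65 °C
Reagents that add atoms: none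
Why: Hydroboration of the styrene with 9-BBN places boron on the terminal carbon, and the primary alkylborane then undergoes a B-alkyl Suzuki–Miyaura coupling with the aryl bromide; no hydrogen gas is used, so both benzyl ethers survive.

Step 4
Reactants: 6 1-(benzyloxy)-3-{2-[3-(benzyloxy)phenyl]ethyl}-5-methoxybenzene
Product: 7 1-(benzyloxy)-2,4-dibromo-3-{2-[5-(benzyloxy)-2-bromophenyl]ethyl}-5-methoxybenzene
Conditions: NBS (3.1 equiv), MeCN–CH2Cl2, 0 °C to rt, dark
Reagents that add atoms: N-bromosuccinimide, O=C1CCC(=O)N1Br
Why: Electrophilic aromatic bromination in a polar solvent; ring A reacts at C4 and C6 (each para to one alkoxy group and ortho to the other) and not at C2 between the two alkoxy groups, and ring B reacts at C6 para to its benzyloxy group. Each bromine deactivates its own ring, so the reaction should stop at three.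

Step 5
Reactants: 7 1-(benzyloxy)-2,4-dibromo-3-{2-[5-(benzyloxy)-2-bromophenyl]ethyl}-5-methoxybenzene
Product: 9 4-(benzyloxy)-2-{2-[5-(benzyloxy)-2-formylphenyl]ethyl}-6-methoxybenzene-1,3-dicarbaldehyde, via threefold aryllithium 8 (not isolated)
Conditions: t-BuLi (6.2 equiv), THF, −78 °C; DMF, −78 to 0 °C; 1 M aq HCl
Reagents that add atoms: N,N-dimethylformamide, CN(C)C=O
Why: Bromine–lithium exchange with two equivalents of t-BuLi per bromine is faster at −78 °C than deprotonation of the benzylic ether CH2 groups, and no aryllithium has an ortho leaving group. Each aryllithium adds once to DMF to give a stable tetrahedral lithium alkoxide that releases the aldehyde only on acidic work-up (formylation of an aryllithium with a formamide).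

Step 6
Reactants: 9 4-(benzyloxy)-2-{2-[5-(benzyloxy)-2-formylphenyl]ethyl}-6-methoxybenzene-1,3-dicarbaldehyde; 10 1-(benzyloxy)-4-bromobenzene (the first of the three equivalents that enter 12)
Product: 12 (4-(benzyloxy)-2-{2-[5-(benzyloxy)-2-{[4-(benzyloxy)phenyl](hydroxy)methyl}phenyl]ethyl}-6-methoxy-1,3-phenylene)bis{[4-(benzyloxy)phenyl]methanol} (mixture of diastereomers), via 4-(benzyloxy)phenylmagnesium bromide 11 (not isolated)
Conditions: 10 (4.5 equiv), Mg (5 equiv), cat. I2, THF, reflux; then 9 in THF added to the solution of 11, 0 °C to rt; sat. aq NH4Cl
Reagents that add atoms: 1-(benzyloxy)-4-bromobenzene 10 (second and third equivalents as two molecules), Brc1ccc(OCc2ccccc2)cc1.Brc1ccc(OCc2ccccc2)cc1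
Why: Polar 1,2-addition of an aryl Grignard reagent to aromatic aldehydes, the standard route to diarylmethanols, is run three times on one molecule: three molecules of 11, each made from one molecule of 10, add to the three formyl groups of 9 and form the three bonds between the carbinol carbons and the outer rings. Neither partner can divert: 11 has no beta-hydrogen for reduction, the formyl groups of 9 have no alpha-hydrogen for enolisation, and the methyl and benzyl ethers are inert to the reagent. The two formyl groups on ring A are flanked by an alkoxy group and the bridge, but the ortho alkoxy oxygen can bind magnesium and deliver the aryl group, and a formyl carbon is small enough to be reached between two ortho substituents. The three sites are independent, so the only selectivity needed is completeness, which the excess of 11 (4.5 equivalents for three sites) secures; adding 9 to the reagent also keeps free aldehyde away from magnesium alkoxide already formed and so suppresses Oppenauer-type hydride transfer. No ring is closed. The three carbinol carbons become stereocentres without any controlling element, since they are remote from one another and the substrate is achiral; 12 is therefore a mixture of racemic diastereomers, which is harmless because step 7 turns all three centres into CH2. Quenching with NH4Cl keeps the medium near neutral, because the electron-rich carbinols ionise in acid.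

Step 7
Reactants: 12 (4-(benzyloxy)-2-{2-[5-(benzyloxy)-2-{[4-(benzyloxy)phenyl](hydroxy)methyl}phenyl]ethyl}-6-methoxy-1,3-phenylene)bis{[4-(benzyloxy)phenyl]methanol}
Product: 13 2,4-bis(4-hydroxybenzyl)-3-{2-[5-hydroxy-2-(4-hydroxybenzyl)phenyl]ethyl}-5-methoxyphenol (CNP0147493.0)
Conditions: H2 (4 bar), 10% Pd/C, EtOAc–EtOH, cat. HCl, rt
Reagents that add atoms: none
Why: Catalytic hydrogenolysis removes the five O-benzyl groups; each carbinol is then a doubly benzylic alcohol on a para-hydroxyphenyl ring, which loses water under the trace of acid to a quinone-methide-type cation that is reduced on the palladium surface. The aryl methyl ether and the rings are untouched, and the three stereocentres of 12 disappear.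

## Compound list

1 | 3-bromo-5-methoxyphenol | COc1cc(O)cc(Br)c1 | starting material
2 | 1-(benzyloxy)-3-bromo-5-methoxybenzene | COc1cc(Br)cc(OCc2ccccc2)c1 | intermediate
3 | 3-(benzyloxy)benzaldehyde | O=Cc1cccc(OCc2ccccc2)c1 | starting material
4 | 1-(benzyloxy)-3-ethenylbenzene | C=Cc1cccc(OCc2ccccc2)c1 | intermediate
5 | 9-[2-(3-benzyloxyphenyl)ethyl]-9-borabicyclo[3.3.1]nonane | C(Cc1cccc(OCc2ccccc2)c1)B1C2CCCC1CCC2 | intermediate (not isolated)
6 | 1-(benzyloxy)-3-{2-[3-(benzyloxy)phenyl]ethyl}-5-methoxybenzene | COc1cc(OCc2ccccc2)cc(CCc2cccc(OCc3ccccc3)c2)c1 | intermediate
7 | 1-(benzyloxy)-2,4-dibromo-3-{2-[5-(benzyloxy)-2-bromophenyl]ethyl}-5-methoxybenzene | COc1cc(OCc2ccccc2)c(Br)c(CCc2cc(OCc3ccccc3)ccc2Br)c1Br | intermediate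
8 | threefold aryllithium (lithium in place of each bromine of 7) | COc1cc(OCc2ccccc2)c([Li])c(CCc2cc(OCc3ccccc3)ccc2[Li])c1[Li] | intermediate (not isolated)
9 | 4-(benzyloxy)-2-{2-[5-(benzyloxy)-2-formylphenyl]ethyl}-6-methoxybenzene-1,3-dicarbaldehyde | COc1cc(OCc2ccccc2)c(C=O)c(CCc2cc(OCc3ccccc3)ccc2C=O)c1C=O | intermediate
10 | 1-(benzyloxy)-4-bromobenzene | Brc1ccc(OCc2ccccc2)cc1 | starting material
11 | 4-(benzyloxy)phenylmagnesium bromide | Br[Mg]c1ccc(OCc2ccccc2)cc1 | intermediate (not isolated)
12 | (4-(benzyloxy)-2-{2-[5-(benzyloxy)-2-{[4-(benzyloxy)phenyl](hydroxy)methyl}phenyl]ethyl}-6-methoxy-1,3-phenylene)bis{[4-(benzyloxy)phenyl]methanol}, mixture of diastereomers | COc1cc(OCc2ccccc2)c(C(O)c2ccc(OCc3ccccc3)cc2)c(CCc2cc(OCc3ccccc3)ccc2C(O)c2ccc(OCc3ccccc3)cc2)c1C(O)c1ccc(OCc2ccccc2)cc1 | intermediate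
13 | 2,4-bis(4-hydroxybenzyl)-3-{2-[5-hydroxy-2-(4-hydroxybenzyl)phenyl]ethyl}-5-methoxyphenol (CNP0147493.0) | COc1cc(O)c(Cc2ccc(O)cc2)c(CCc2cc(O)ccc2Cc2ccc(O)cc2)c1Cc1ccc(O)cc1 | target

## Step count and least certain steps

Total step count: 7. Longest linear sequence: 6 steps (from 1 through steps 1, 3, 4, 5, 6 and 7, or from 3 through steps 2 to 7).

**Step 6 (key step).**
- What may go wrong: the addition may stall after one or two formyl groups, either because partly added magnesium alkoxides leave solution or because the second formyl group of ring A becomes shielded. A magnesium diarylmethoxide may transfer hydride to a formyl group that is still free, giving a diaryl ketone that takes up a second aryl group. The electron-rich carbinols may ionise during work-up or chromatography.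
- Fallback: the same three carbinol carbons are made with the roles inverted. Setting out from tribromide 7, the threefold aryllithium 8 is generated as in step 5 and quenched at −78 °C in THF with 4-(benzyloxy)benzaldehyde F1 (a catalogue aldehyde, three molecules taken up per molecule of 8, used in slight excess) in place of DMF. Work-up with aqueous NH4Cl gives 12, where the route is rejoined.
- What the fallback changes: the hindered partner is now the nucleophile and the unhindered aldehyde the electrophile, and no free core aldehyde is present at any time.
- Why it is not the first choice: it puts the polyanion risk and the carbinol formation into one flask. In the main route, 9 is a single compound that can be purified before the diastereomer mixture is formed.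

**Step 5.**
- What may go wrong: the exchange may be incomplete, or the polylithiated arene may be partly protonated by traces of proton sources or by the benzylic OCH2 groups (followed by Wittig rearrangement). Products lacking one or two formyl groups would result. The trianion may also aggregate and precipitate.
- Fallback: setting out from 7, a threefold Suzuki–Miyaura coupling with potassium vinyltrifluoroborate (Pd(OAc)2, SPhos, K3PO4, toluene–water, 90 °C) would give 1-(benzyloxy)-3-{2-[5-(benzyloxy)-2-ethenylphenyl]ethyl}-2,4-diethenyl-5-methoxybenzene F2. Its three vinyl groups would then be cleaved by Lemieux–Johnson oxidation (K2OsO4·2H2O cat., NaIO4, 2,6-lutidine, dioxane–water) to the trialdehyde 9, where the route is rejoined. No organolithium is involved.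

**Step 7.**
- What may go wrong: the hydrogenolysis may stop at partly deoxygenated polyphenols at the two crowded ring A carbinols once the benzyl ethers are gone. A benzylic cation may also be captured before it is reduced, either by C2 of ring B (closing a seven-membered ring from a ring A cation) or by C2 of ring A of a second molecule.
- Fallback: deoxygenation and deprotection are separated. Setting out from 12, ionic hydrogenation with a large excess of Et3SiH and CF3CO2H in CH2Cl2 at −20 to 0 °C would reduce the three carbinols to 1-(benzyloxy)-2,4-bis[4-(benzyloxy)benzyl]-3-{2-[5-(benzyloxy)-2-(4-(benzyloxy)benzyl)phenyl]ethyl}-5-methoxybenzene F3. The silane should trap each cation faster than an arene can. Acid-free hydrogenolysis (H2, 10% Pd/C, EtOAc–MeOH, rt) then removes the five benzyl ethers and rejoins the route at 13.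

**Step 4.**
- What may go wrong: positional control may be lost, with attack at C2 of ring A or at a second position of ring B before all three intended carbons carry bromine. The reaction may stall at a dibromide. Radical bromination of the bridge may occur if light is not excluded.
- Fallback: the halogen is changed, and with it the steric demand of the electrophile and the exchange chemistry. Setting out from 6, N-iodosuccinimide (3.1 equiv) with catalytic CF3CO2H in MeCN would give 1-(benzyloxy)-3-{2-[5-(benzyloxy)-2-iodophenyl]ethyl}-2,4-diiodo-5-methoxybenzene F4. The larger iodine electrophile avoids the doubly flanked C2 and does not start benzylic radical chains. Iodine–lithium exchange of F4 with t-BuLi in THF at −78 °C leads to the threefold aryllithium 8, where the route is rejoined before the DMF quench of step 5.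

## Further compounds

F1 | step 6 | 4-(benzyloxy)benzaldehyde (purchased reagent of the fallback) | O=Cc1ccc(OCc2ccccc2)cc1
F2 | step 5 | 1-(benzyloxy)-3-{2-[5-(benzyloxy)-2-ethenylphenyl]ethyl}-2,4-diethenyl-5-methoxybenzene | COc1cc(OCc2ccccc2)c(C=C)c(CCc2cc(OCc3ccccc3)ccc2C=C)c1C=C
F3 | step 7 | 1-(benzyloxy)-2,4-bis[4-(benzyloxy)benzyl]-3-{2-[5-(benzyloxy)-2-(4-(benzyloxy)benzyl)phenyl]ethyl}-5-methoxybenzene | COc1cc(OCc2ccccc2)c(Cc2ccc(OCc3ccccc3)cc2)c(CCc2cc(OCc3ccccc3)ccc2Cc2ccc(OCc3ccccc3)cc2)c1Cc1ccc(OCc2ccccc2)cc1
F4 | step 4 | 1-(benzyloxy)-3-{2-[5-(benzyloxy)-2-iodophenyl]ethyl}-2,4-diiodo-5-methoxybenzene | COc1cc(OCc2ccccc2)c(I)c(CCc2cc(OCc3ccccc3)ccc2I)c1I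
A1 | alternative 1 | tert-butyl 5-[4-(benzyloxy)phenyl]-3-oxopentanoate | CC(C)(C)OC(=O)CC(=O)CCc1ccc(OCc2ccccc2)cc1
A2 | alternative 1 | methyl 2-[4-(benzyloxy)benzyl]-5-{5-(benzyloxy)-2-[4-(benzyloxy)benzyl]phenyl}penta-2,3-dienoate | COC(=O)C(Cc1ccc(OCc2ccccc2)cc1)=C=CCc1cc(OCc2ccccc2)ccc1Cc1ccc(OCc2ccccc2)cc1
A3 | alternative 1 | tert-butyl 3,5-bis[4-(benzyloxy)benzyl]-4-{2-[5-(benzyloxy)-2-(4-(benzyloxy)benzyl)phenyl]ethyl}-2,6-dihydroxybenzoate | CC(C)(C)OC(=O)c1c(O)c(Cc2ccc(OCc3ccccc3)cc2)c(CCc2cc(OCc3ccccc3)ccc2Cc2ccc(OCc3ccccc3)cc2)c(Cc2ccc(OCc3ccccc3)cc2)c1O
A4 | alternative 2 | 4-(benzyloxy)-3-[4-(benzyloxy)benzyl]-6-methoxy-2-(trimethylsilyl)phenyl trifluoromethanesulfonate | COc1cc(OCc2ccccc2)c(Cc2ccc(OCc3ccccc3)cc2)c([Si](C)(C)C)c1OS(=O)(=O)C(F)(F)F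
A5 | alternative 2 | methyl 3-[4-(benzyloxy)phenyl]-3-oxopropanoate | COC(=O)CC(=O)c1ccc(OCc2ccccc2)cc1
A6 | alternative 2 | methyl 2-{3-(benzyloxy)-6-[4-(benzyloxy)benzoyl]-2-[4-(benzyloxy)benzyl]-5-methoxyphenyl}acetate | COc1cc(OCc2ccccc2)c(Cc2ccc(OCc3ccccc3)cc2)c(CC(=O)OC)c1C(=O)c1ccc(OCc2ccccc2)cc1
A7 | alternative 3 | 1-(benzyloxy)-3-iodo-5-methoxybenzene | COc1cc(I)cc(OCc2ccccc2)c1
A8 | alternative 3 | 1-(benzyloxy)-4-(chloromethyl)benzene | ClCc1ccc(OCc2ccccc2)cc1
A9 | alternative 3 | 4-(benzyloxy)-1-[4-(benzyloxy)benzyl]-2-ethenylbenzene | C=Cc1cc(OCc2ccccc2)ccc1Cc1ccc(OCc2ccccc2)cc1
A10 | alternative 3 | (E)-1-(benzyloxy)-2,4-bis[4-(benzyloxy)benzyl]-3-{2-[5-(benzyloxy)-2-(4-(benzyloxy)benzyl)phenyl]ethenyl}-5-methoxybenzene | COc1cc(OCc2ccccc2)c(Cc2ccc(OCc3ccccc3)cc2)c(/C=C/c2cc(OCc3ccccc3)ccc2Cc2ccc(OCc3ccccc3)cc2)c1Cc1ccc(OCc2ccccc2)cc1
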